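**Retrosynthetic overview**
1. The C4–OH goes on last. The target comes from 2-methoxy-6-pentadecylphenyl acetate by sterically controlled C–H borylation/oxidation, so the free OH arrives after the only other phenol is already acetylated and the two phenols never need differentiating.
2. The aryl–alkyl C–C bond comes from a Negishi coupling of 2-bromo-6-methoxyphenyl acetate with pentadecylzinc bromide, made from 1-bromopentadecane.
3. The O-acetyl bond comes from commercial 2-bromo-6-methoxyphenol and Ac2O.
4. No ring is formed, because the single benzene ring is bought, and there is no stereocentre to set.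

Assumption: the target has no stereocentre and is achiral, so the given SMILES is the complete structure and no enantiocontrol is needed.

Step 1
Reactants: 1 2-bromo-6-methoxyphenol
Product: 2 2-bromo-6-methoxyphenyl acetate
Conditions: Ac2O (1.5 equiv), DMAP (5 mol %), pyridine, 0 °C to rt, 3 h
Reagents that add atoms: acetic anhydride, CC(=O)OC(C)=O
Why: DMAP-catalysed O-acylation (nucleophilic-catalysis esterification) acetylates the only hydroxyl present, so the hindered ester of the target is in place before a second phenol exists, and no stereocentre is formed.

Step 2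
Reactants: 2 2-bromo-6-methoxyphenyl acetate; 3 1-bromopentadecane
Product: 5 2-methoxy-6-pentadecylphenyl acetate, via pentadecylzinc bromide 4 (not isolated)
Conditions: 3 (1.4 equiv), Zn dust (2 equiv), LiCl (2 equiv), THF, 50 °C, 16 h; then 2 (1.0 equiv), Pd(OAc)2 (2 mol %), SPhos (4 mol %), THF, rt to 40 °C, 12 h; aq NH4Cl work-up
Reagents that add atoms: zinc, [Zn] (stays only in intermediate 4)
Why: In this LiCl-assisted zinc insertion followed by Negishi cross-coupling, the primary alkylzinc halide leaves the aryl ester alone, and SPhos on zerovalent palladium speeds oxidative addition into the electron-rich bromide and lets reductive elimination outrun beta-hydride elimination, with no stereocentre formed.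

Step 3
Reactants: 5 2-methoxy-6-pentadecylphenyl acetate
Product: 7 4-hydroxy-2-methoxy-6-pentadecylphenyl acetate, via arylboronic acid pinacol ester 6 (not isolated)
Conditions: [Ir(OMe)(cod)]2 (1.5 mol %), 4,4'-di-tert-butyl-2,2'-bipyridine (3 mol %), B2pin2 (1.0 equiv), THF, 80 °C, 16 h; evaporate; then KHSO5 (1.05 equiv, as 2KHSO5·KHSO4·K2SO4), acetone/H2O, rt, 10 min; aq NaHSO3 quench
Reagents that add atoms: bis(pinacolato)diboron, CC1(C)OB(OC1(C)C)B1OC(C)(C)C(C)(C)O1 (Bpin of intermediate 6); potassium peroxymonosulfate KHSO5, [K+].[O-]S(=O)(=O)OO (the new phenolic O of 7)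
Why: Iridium-catalysed aromatic C–H borylation of a 1,2,3-trisubstituted arene is sterically governed and takes only the C–H flanked by two hydrogens (para to OAc), and the one-pot, slightly acidic peroxymonosulfate ipso-oxidation of the C–B bond gives the phenol without touching the acetate or creating a stereocentre.

**Compound list**
1 | 2-bromo-6-methoxyphenol | COc1cccc(Br)c1O | starting material
2 | 2-bromo-6-methoxyphenyl acetate | COc1cccc(Br)c1OC(C)=O | intermediate
3 | 1-bromopentadecane | CCCCCCCCCCCCCCCBr | starting material
4 | pentadecylzinc bromide | CCCCCCCCCCCCCCC[Zn]Br | intermediate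
5 | 2-methoxy-6-pentadecylphenyl acetate | CCCCCCCCCCCCCCCc1cccc(OC)c1OC(C)=O | intermediate
6 | 2-methoxy-6-pentadecyl-4-(4,4,5,5-tetramethyl-1,3,2-dioxaborolan-2-yl)phenyl acetate | CCCCCCCCCCCCCCCc1cc(B2OC(C)(C)C(C)(C)O2)cc(OC)c1OC(C)=O | intermediate
7 | 4-hydroxy-2-methoxy-6-pentadecylphenyl acetate (achiral) | CCCCCCCCCCCCCCCc1cc(O)cc(OC)c1OC(C)=O | target

Total step count: 3.
Longest linear sequence: 3 (1 → 2 → 5 → 7).

**Steps most likely to fail**
The route has only three steps, so all three are listed. The order of falling risk is step 3, step 2, step 1.

**Risk at step 1.** The acylation itself is safe. The weak point is that the aryl acetate is installed early and could be partly lost in the organometallic step. The fallback sets out from 1 and comes back at 5 by inverting the order of events. Compound 1 is coupled as the free phenol with 4, added slowly to Pd(OAc)2/SPhos in THF at rt, where coupling is faster than protonation of the zinc reagent. This gives 2-methoxy-6-pentadecylphenol F1. Acetylation of this phenol with Ac2O, DMAP and pyridine then gives 5, so no ester has to survive the coupling.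

**Risk at step 2.** Zinc insertion into the long-chain bromide may be sluggish, and the ortho-substituted, electron-rich bromide may give reduced arene. The fallback sets out from 2 and comes back at 5, replacing the sp3–sp2 coupling by an sp–sp2 coupling plus reduction.
- Sonogashira reaction of 2 with commercial 1-pentadecyne (PdCl2(PPh3)2, CuI, Et3N/DMF, 70 °C) gives 2-methoxy-6-(pentadec-1-yn-1-yl)phenyl acetate F2. The tertiary amine does not cleave the acetate, and the acetate in turn blocks benzofuran formation.
- Full hydrogenation (H2 1 atm, Pd/C, EtOAc, rt) then gives 5.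

**Risk at step 3.** Regiocontrol rests on sterics alone, the catalyst may be slow on this substrate, and the hydroquinone monoester could be over-oxidised. The fallback sets out from 5 and comes back at 7, replacing C–H activation by quinone chemistry and hindrance-controlled deacylation.
- Methanolysis of 5 (K2CO3, MeOH, rt) gives 2-methoxy-6-pentadecylphenol F1.
- Teuber oxidation of the free para position with (KSO3)2NO (2.5 equiv, KH2PO4 buffer, acetone/H2O) gives 2-methoxy-6-pentadecyl-1,4-benzoquinone F3.
- Reductive acetylation (Zn dust, Ac2O, NaOAc, rt) gives 2-methoxy-6-pentadecylbenzene-1,4-diyl diacetate F4.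
- Brief methanolysis (K2CO3 0.3 equiv, MeOH/THF, 0 °C, stopped once F4 is consumed) removes only the exposed 4-acetate and gives 7. The 1-acetate is shielded by the flanking OMe group and the C15 chain.

**Further compounds**
F1 | step 1 | 2-methoxy-6-pentadecylphenol | CCCCCCCCCCCCCCCc1cccc(OC)c1O
F2 | step 2 | 2-methoxy-6-(pentadec-1-yn-1-yl)phenyl acetate | CCCCCCCCCCCCCC#Cc1cccc(OC)c1OC(C)=O
F3 | step 3 | 2-methoxy-6-pentadecyl-1,4-benzoquinone | CCCCCCCCCCCCCCCC1=CC(=O)C=C(OC)C1=O
F4 | step 3 | 2-methoxy-6-pentadecylbenzene-1,4-diyl diacetate | CCCCCCCCCCCCCCCc1cc(OC(C)=O)cc(OC)c1OC(C)=O
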